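(The earlier runs and the new flask were computed from invented constants, and the scatter is random.)

The product of the violet flask, chains grown from initiator, was the one item of the meeting: how long they stand after 30 h, and how much free monomer has reacted by then.

| flask | free monomer | transfer agent | protic impurity | initiator | remark | time |
|---|---|---|---|---|---|---|
| violet | 0.10 M | 0.030 M | 0.10 M | 1.3 mM | the very flask that is asked about, followed so far |  |
| grey | 0.10 M | 0.030 M | 0.10 M | 2.6 mM | run made earlier |  |
| flask | 0.10 M | 0.0300 M | 0.100 M | 1.3 mM |  | 30 h |

| run | time / h | monomer in chains / % | free monomer / % |
|---|---|---|---|
| violet | 0.333 | 0.3 | 98.1 |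
| violet | 0.833 | 1.1 | 96.3 |
| violet | 1.50 | 2.2 | 92.8 |
| violet | 2.50 | 4.1 | 88.4 |
| grey | 8.00 | 18.4 | 64.5 |
| grey | 15.0 | 22.0 | 50.4 |
| grey | 25.0 | 24.3 | 38.3 |
| grey | 30.0 | 24.5 | 34.3 |

(standard deviation of a reading: 0.5 percentage points)

* average number of monomer units in a chain (chains begun, living or dead) at 30 h
* part of the free monomer that has reacted at 30 h

- the average divides the monomer in chains by the number of chains begun, living and dead together
- the analysis behind the earlier runs scatters by 0.5 percentage points, standard deviation
- steps under discussion: free monomer + initiator -> living end + monomer in chains; free monomer + living end -> monomer in chains + living end; living end + transfer agent -> dead chain; protic impurity + free monomer -> quenched substrate; living end + free monomer -> dead end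
- the earlier runs do not show the number of chains; that part of a forecast is a guess

The first speaker noted that the grey run had nearly stopped growing: monomer in chains read 24.3% after 25.0 h and 24.5% after 30.0 h, against a scatter of 0.5 percentage points.

The second speaker went to the board. A living end either adds free monomer or dies. If both steps are first order in living end, then dividing the rate of growth by the rate of loss of living ends cancels c(living end), but the ratio keeps c(free monomer) and c(transfer agent), and c(free monomer) falls as the flask runs, so time does not wholly drop out. Free monomer and transfer agent are charged alike in grey and violet, so she carried the grey length over to violet as an estimate and not as an equality, since the initiator charges differ and c(free monomer) need not fall alike in the two.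

She therefore took 24.5% of 0.10 M over 2.6 mM from the grey run, which gives 9.42 units per initiator charged, the chain yield (a kinetic chain length, in the usual term). This counts every initiator as a chain begun, which the runs do not show. Her dp for the violet flask was thus 9.42.

The forecast stood somewhat higher, at dp 10.5 (8.5 to 14), with c 58% (54% to 62%). Of its dp, the forecaster said: “This is the guessed part”.

The flask gives dp 9.73 and c 57.1%, both within the forecast's ranges. After 30.0 h the flask has 0% of its initiator left, so the chains begun match the charge. Carried over, 9.42 times that charge puts 12.2% of the free monomer charged into chains, and the flask holds 12.7%.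

    free monomer + initiator → living end + monomer in chains (k = 0.00430 L mol⁻¹ s⁻¹)
    free monomer + living end → monomer in chains + living end, rate k2*[living end]*[free monomer] (k = 0.00410 L mol⁻¹ s⁻¹)
    living end + transfer agent → dead chain (kL = 5.30 × 10⁻⁴ L mol⁻¹ s⁻¹)
    protic impurity + free monomer → quenched substrate (k = 8.50 × 10⁻⁵ L mol⁻¹ s⁻¹)
    living end + free monomer → dead end (k = 2.40 × 10⁻⁴ L mol⁻¹ s⁻¹)

A neighbouring flask with 3.3 × 10⁻⁴ M of initiator, all else the same, should by the chain yield again have dp 9.42, with 3.11% in chains. Computed, it gives dp 10.1 and 3.32%.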